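**Strategy.** The side chain is cut between its second and third CH2 counted from C6, the quaternary carbon of the 1,2-dioxane ring that carries the methyl group and a peroxide oxygen. Because this bond lies β,γ to C6, C6 is treated as a latent ketone. A cyclopropanol built on the future C6 (from an (S)-citramalate-derived ester) opens under strain release to a zinc homoenolate, which nickel couples with the redox-active ester of an 8-aryloctanoic acid with loss of CO2. The C6 ketone then becomes the exo-methylene that takes up O2 (cobalt-mediated peroxidation), and the peroxide closes onto a C4 butenolide to give the cis-fused dioxane–lactone.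

Key step: step 8

Remark on the chemistry: the target is taken exactly as the SMILES defines it, (3S,4S,6R) in plakortolide numbering (C1 lactone carbonyl, C2 CH2, C3 CH–OO, C4 C(Me)–O, C5 ring CH2, C6 C(Me)–OO; side chain C1′–C9′ outward from C6). C4 comes from (S)-citramalic acid and C3 is set by C4 in the ring closure. C6 is created without facial control in step 13; both C6 epimers are expected and the (6R) compound is isolated by chromatography after step 14.

**Step 1**
Reactants: 1 tert-butyl(4-iodophenoxy)dimethylsilane; 2 oct-7-ynoic acid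
Product: 3 8-{4-[(tert-butyldimethylsilyl)oxy]phenyl}oct-7-ynoic acid
Conditions: PdCl2(PPh3)2 (2 mol %), CuI (4 mol %), Et3N, THF, rt
Reagents that add atoms: none
Why: Sonogashira coupling of the aryl iodide with the terminal alkyne should proceed at room temperature, the free acid being carried as its ammonium carboxylate.

**Step 2**
Reactants: 3 8-{4-[(tert-butyldimethylsilyl)oxy]phenyl}oct-7-ynoic acid
Product: 4 8-{4-[(tert-butyldimethylsilyl)oxy]phenyl}octanoic acid
Conditions: H2 (1 atm), 10% Pd/C, EtOAc, rt
Reagents that add atoms: none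
Why: Heterogeneous catalytic hydrogenation saturates the alkyne to the alkane without touching the aryl silyl ether or the acid.

**Step 3**
Reactants: 4 8-{4-[(tert-butyldimethylsilyl)oxy]phenyl}octanoic acid
Product: 5 1,3-dioxoisoindolin-2-yl 8-{4-[(tert-butyldimethylsilyl)oxy]phenyl}octanoate
Conditions: N-hydroxyphthalimide, DIC, DMAP (cat.), CH2Cl2, rt
Reagents that add atoms: N-hydroxyphthalimide, O=C1N(O)C(=O)c2ccccc12
Why: Carbodiimide (Steglich-type) esterification gives the redox-active ester that later serves as the precursor of the primary alkyl radical.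

**Step 4**
Reactants: 6 (S)-citramalic acid
Product: 7 dimethyl (2S)-2-hydroxy-2-methylbutanedioate
Conditions: MeOH, AcCl (cat., HCl in situ), rt
Reagents that add atoms: methanol, CO
Why: Fischer esterification under mild HCl catalysis; the quaternary carbinol centre has no α-hydrogen and cannot epimerize.

**Step 5**
Reactants: 7 dimethyl (2S)-2-hydroxy-2-methylbutanedioate
Product: 8 methyl (3S)-3,4-dihydroxy-3-methylbutanoate
Conditions: BH3·SMe2 (1.05 equiv), NaBH4 (5 mol %), THF, 0 °C → rt; MeOH quench
Reagents that add atoms: none
Why: Hydroxyl-directed borane reduction: the alkoxyborane formed at the tertiary OH delivers hydride through a five-membered chelate, so only the adjacent ester should be reduced and the CH2CO2Me group should survive.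

**Step 6**
Reactants: 8 methyl (3S)-3,4-dihydroxy-3-methylbutanoate
Product: 9 methyl 2-[(4S)-2,2,4-trimethyl-1,3-dioxolan-4-yl]acetate
Conditions: 2,2-dimethoxypropane, TsOH·H2O (cat.), acetone–MeOH, rt
Reagents that add atoms: 2,2-dimethoxypropane, COC(C)(C)OC
Why: Acid-catalysed transketalization of the 1,2-diol gives the dioxolane, and the methanol in the medium returns any lactonized material to the methyl ester.

**Step 7**
Reactants: 9 methyl 2-[(4S)-2,2,4-trimethyl-1,3-dioxolan-4-yl]acetate
Product: 10 1-{[(4S)-2,2,4-trimethyl-1,3-dioxolan-4-yl]methyl}cyclopropan-1-ol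
Conditions: EtMgBr (2.5 equiv), Ti(OiPr)4 (20 mol %), THF, 0 °C → rt; aq. NH4Cl
Reagents that add atoms: ethylmagnesium bromide, CC[Mg]Br
Why: Kulinkovich reaction: the titanacyclopropane generated from EtMgBr and Ti(OiPr)4 adds twice to the ester carbonyl as a 1,2-dicarbanion equivalent, giving the cyclopropanol whose carbinol carbon is the future C6 and whose ring CH2 groups are the future C1′ and C2′.

**Step 8**
Reactants: 10 1-{[(4S)-2,2,4-trimethyl-1,3-dioxolan-4-yl]methyl}cyclopropan-1-ol; 5 1,3-dioxoisoindolin-2-yl 8-{4-[(tert-butyldimethylsilyl)oxy]phenyl}octanoate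
Product: 12 11-{4-[(tert-butyldimethylsilyl)oxy]phenyl}-1-[(4S)-2,2,4-trimethyl-1,3-dioxolan-4-yl]undecan-2-one, via zinc homoenolate 11 (not isolated)
Conditions: 10 (2.0 equiv), Et2Zn (1.0 equiv), THF–DMA, 0 → 40 °C; then 5 (1.0 equiv), NiCl2·glyme (20 mol %), 4,4′-di-tert-butyl-2,2′-bipyridine (40 mol %), rt; aq. NH4Cl
Reagents that add atoms: none
Why: Et2Zn deprotonates two molecules of 10, and the zinc cyclopropoxide relieves its ring strain by β-carbon scission of a C6–CH2 bond to give the C-bound zinc homoenolate 11, in which C2′ carries the metal and C6 is a ketone. Ni(I) reduces the redox-active ester 5 by single-electron transfer, the radical anion loses phthalimide anion and CO2, and the resulting primary radical (the future C3′) is captured by the alkylnickel(II) formed by transmetalation of 11, after which reductive elimination from Ni(III) forms the C2′–C3′ bond. The closest known reaction types are the nickel-catalysed decarboxylative Negishi alkyl–alkyl coupling of N-hydroxyphthalimide esters with dialkylzincs and the nickel-catalysed β-alkylation of cyclopropanol-derived homoenolates with such esters. No ring is closed and no stereocentre is created; the C4 centre in the dioxolane is remote from the reacting carbons and is carried through unchanged. The step needs cross-coupling to win over O-acylation of the cyclopropoxide by the active ester, protonation or β-hydride elimination of the homoenolate and dimerization of the radical; complete ring opening before 5 is added, carbonyl chelation in the β-metalated ketone and the bipyridine ligand should secure this. Regiochemistry of ring opening is not an issue because the two ring CH2 groups of 10 are equivalent.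

**Step 9**
Reactants: 12 11-{4-[(tert-butyldimethylsilyl)oxy]phenyl}-1-[(4S)-2,2,4-trimethyl-1,3-dioxolan-4-yl]undecan-2-one
Product: 13 tert-butyldimethyl(4-{10-methylidene-11-[(4S)-2,2,4-trimethyl-1,3-dioxolan-4-yl]undecyl}phenoxy)silane
Conditions: Ph3PCH3Br, KHMDS, THF, 0 °C → rt
Reagents that add atoms: methyltriphenylphosphonium bromide, C[P+](c1ccccc1)(c1ccccc1)c1ccccc1.[Br-]
Why: Wittig methylenation of the unhindered dialkyl ketone with the non-stabilized ylide; a hindered amide base and low temperature should limit enolization and β-elimination of the dioxolane oxygen.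

**Step 10**
Reactants: 13 tert-butyldimethyl(4-{10-methylidene-11-[(4S)-2,2,4-trimethyl-1,3-dioxolan-4-yl]undecyl}phenoxy)silane
Product: 14 (2S)-13-{4-[(tert-butyldimethylsilyl)oxy]phenyl}-2-methyl-4-methylidenetridecane-1,2-diol
Conditions: AcOH–H2O (4:1), 40 °C
Reagents that add atoms: none
Why: Acid-catalysed hydrolysis of the isopropylidene ketal; the aryl silyl ether and the 1,1-disubstituted alkene should tolerate aqueous acetic acid at this temperature.

**Step 11**
Reactants: 14 (2S)-13-{4-[(tert-butyldimethylsilyl)oxy]phenyl}-2-methyl-4-methylidenetridecane-1,2-diol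
Product: 15 (2S)-13-{4-[(tert-butyldimethylsilyl)oxy]phenyl}-2-hydroxy-2-methyl-4-methylidenetridecanal
Conditions: SO3·pyridine, DMSO, i-Pr2NEt, CH2Cl2, 0 °C
Reagents that add atoms: none
Why: Parikh–Doering (activated DMSO) oxidation converts the primary alcohol to the aldehyde; the tertiary alcohol cannot be oxidized, the reagent does not cleave the 1,2-diol as iodine(III) or periodinane oxidants can, and 15 has no α-hydrogen and is used crude.

**Step 12**
Reactants: 15 (2S)-13-{4-[(tert-butyldimethylsilyl)oxy]phenyl}-2-hydroxy-2-methyl-4-methylidenetridecanal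
Product: 17 (5S)-5-(11-{4-[(tert-butyldimethylsilyl)oxy]phenyl}-2-methylideneundecyl)-5-methylfuran-2(5H)-one, via Z-enoate 16 (not isolated)
Conditions: (CF3CH2O)2P(O)CH2CO2Me, KHMDS, 18-crown-6, THF, −78 °C; then rt, PPTS (cat.), CH2Cl2
Reagents that add atoms: methyl bis(2,2,2-trifluoroethyl)phosphonoacetate, COC(=O)CP(=O)(OCC(F)(F)F)OCC(F)(F)F
Why: Still–Gennari olefination gives the (Z)-enoate under kinetic control with the electron-poor phosphonate, and the (Z)-γ-hydroxy ester lactonizes with the tertiary OH to the butenolide with loss of methanol; the quaternary C4 cannot epimerize.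

**Step 13**
Reactants: 17 (5S)-5-(11-{4-[(tert-butyldimethylsilyl)oxy]phenyl}-2-methylideneundecyl)-5-methylfuran-2(5H)-one
Product: 18 (5S)-5-{11-{4-[(tert-butyldimethylsilyl)oxy]phenyl}-2-methyl-2-[(triethylsilyl)peroxy]undecyl}-5-methylfuran-2(5H)-one (both epimers at the peroxide carbon)
Conditions: Co(thd)2 (10 mol %), O2 (1 atm), Et3SiH (3 equiv), ClCH2CH2Cl, rt
Reagents that add atoms: dioxygen, O=O; triethylsilane, CC[SiH](CC)CC
Why: Mukaiyama–Isayama hydroperoxysilylation: the cobalt hydride transfers a hydrogen atom to the electron-rich 1,1-disubstituted alkene in preference to the electron-poor, hindered butenolide alkene, the tertiary C6 radical captures O2 and the cobalt peroxide is silylated to the Markovnikov silyl peroxide; the planar radical is trapped from both faces, so C6 is not controlled here and 18 is carried on as a mixture of epimers, of which the (2R) side-chain epimer leads to 20.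

**Step 14**
Reactants: 18 (5S)-5-{11-{4-[(tert-butyldimethylsilyl)oxy]phenyl}-2-methyl-2-[(triethylsilyl)peroxy]undecyl}-5-methylfuran-2(5H)-one (both epimers at the peroxide carbon)
Product: 20 plakortolide F, via hydroperoxy butenolide 19 (not isolated)
Conditions: TBAF/AcOH (1:1, 2.5 equiv), THF, 0 °C; then Et2NH (cat.), CF3CH2OH, rt; chromatography (separation of the C6 epimers)
Reagents that add atoms: none
Why: Buffered fluoride cleaves the O–Si bonds of the silyl peroxide and the aryl silyl ether, and under Et2NH in the protic solvent the hydroperoxide adds to C3 of the butenolide by a 6-exo-trig intramolecular oxa-Michael addition; the C5 tether can deliver oxygen only to the lactone face it occupies, so C3 is set (S) by C4 and the rings are cis-fused, the protic medium protonates the lactone enolate before it can attack the O–O bond, and the C6 epimers, now rigid bicyclic diastereomers, are separated so that the (6R) isomer is 20.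

**Compound list**

1 | tert-butyl(4-iodophenoxy)dimethylsilane | CC(C)(C)[Si](C)(C)Oc1ccc(I)cc1 | starting material
2 | oct-7-ynoic acid | C#CCCCCCC(=O)O | starting material
3 | 8-{4-[(tert-butyldimethylsilyl)oxy]phenyl}oct-7-ynoic acid | CC(C)(C)[Si](C)(C)Oc1ccc(C#CCCCCCC(=O)O)cc1 | intermediate
4 | 8-{4-[(tert-butyldimethylsilyl)oxy]phenyl}octanoic acid | CC(C)(C)[Si](C)(C)Oc1ccc(CCCCCCCC(=O)O)cc1 | intermediate
5 | 1,3-dioxoisoindolin-2-yl 8-{4-[(tert-butyldimethylsilyl)oxy]phenyl}octanoate | CC(C)(C)[Si](C)(C)Oc1ccc(CCCCCCCC(=O)ON2C(=O)c3ccccc3C2=O)cc1 | intermediate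
6 | (S)-citramalic acid, (2S)-2-hydroxy-2-methylbutanedioic acid | C[C@](O)(CC(=O)O)C(=O)O | starting material
7 | dimethyl (2S)-2-hydroxy-2-methylbutanedioate | C[C@](O)(CC(=O)OC)C(=O)OC | intermediate
8 | methyl (3S)-3,4-dihydroxy-3-methylbutanoate | C[C@](O)(CC(=O)OC)CO | intermediate
9 | methyl 2-[(4S)-2,2,4-trimethyl-1,3-dioxolan-4-yl]acetate | C[C@]1(CC(=O)OC)COC(C)(C)O1 | intermediate
10 | 1-{[(4S)-2,2,4-trimethyl-1,3-dioxolan-4-yl]methyl}cyclopropan-1-ol | C[C@]1(CC2(O)CC2)COC(C)(C)O1 | intermediate
11 | bis{3-oxo-4-[(4S)-2,2,4-trimethyl-1,3-dioxolan-4-yl]butyl}zinc (zinc homoenolate, not isolated) | C[C@]1(CC(=O)CC[Zn]CCC(=O)C[C@@]2(C)COC(C)(C)O2)COC(C)(C)O1 | intermediate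
12 | 11-{4-[(tert-butyldimethylsilyl)oxy]phenyl}-1-[(4S)-2,2,4-trimethyl-1,3-dioxolan-4-yl]undecan-2-one | C[C@]1(CC(=O)CCCCCCCCCc2ccc(O[Si](C)(C)C(C)(C)C)cc2)COC(C)(C)O1 | intermediate
13 | tert-butyldimethyl(4-{10-methylidene-11-[(4S)-2,2,4-trimethyl-1,3-dioxolan-4-yl]undecyl}phenoxy)silane | C[C@]1(CC(=C)CCCCCCCCCc2ccc(O[Si](C)(C)C(C)(C)C)cc2)COC(C)(C)O1 | intermediate
14 | (2S)-13-{4-[(tert-butyldimethylsilyl)oxy]phenyl}-2-methyl-4-methylidenetridecane-1,2-diol | C[C@](O)(CC(=C)CCCCCCCCCc1ccc(O[Si](C)(C)C(C)(C)C)cc1)CO | intermediate
15 | (2S)-13-{4-[(tert-butyldimethylsilyl)oxy]phenyl}-2-hydroxy-2-methyl-4-methylidenetridecanal | C[C@](O)(CC(=C)CCCCCCCCCc1ccc(O[Si](C)(C)C(C)(C)C)cc1)C=O | intermediate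
16 | methyl (2Z,4S)-15-{4-[(tert-butyldimethylsilyl)oxy]phenyl}-4-hydroxy-4-methyl-6-methylidenepentadec-2-enoate (not isolated) | C[C@](O)(CC(=C)CCCCCCCCCc1ccc(O[Si](C)(C)C(C)(C)C)cc1)/C=C\C(=O)OC | intermediate
17 | (5S)-5-(11-{4-[(tert-butyldimethylsilyl)oxy]phenyl}-2-methylideneundecyl)-5-methylfuran-2(5H)-one | C[C@]1(CC(=C)CCCCCCCCCc2ccc(O[Si](C)(C)C(C)(C)C)cc2)C=CC(=O)O1 | intermediate
18 | (5S)-5-{11-{4-[(tert-butyldimethylsilyl)oxy]phenyl}-2-methyl-2-[(triethylsilyl)peroxy]undecyl}-5-methylfuran-2(5H)-one, both epimers at the peroxide carbon (centre left undefined in the SMILES) | C[C@]1(CC(C)(OO[Si](CC)(CC)CC)CCCCCCCCCc2ccc(O[Si](C)(C)C(C)(C)C)cc2)C=CC(=O)O1 | intermediate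
19 | (5S)-5-[2-hydroperoxy-11-(4-hydroxyphenyl)-2-methylundecyl]-5-methylfuran-2(5H)-one, both epimers at the peroxide carbon (not isolated) | C[C@]1(CC(C)(OO)CCCCCCCCCc2ccc(O)cc2)C=CC(=O)O1 | intermediate
20 | plakortolide F, (3S,4S,6R), cis-fused 1,2-dioxane/γ-lactone with 4-methyl, 6-methyl and 6-[9-(4-hydroxyphenyl)nonyl] | C[C@@]1(CCCCCCCCCc2ccc(O)cc2)C[C@]2(C)OC(=O)C[C@@H]2OO1 | target

**Step count.** Total: 14 steps (3 for the chain fragment, 4 for the cyclopropanol, 7 after their union). Longest linear sequence: 11 steps (6 → 20, steps 4–14).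

**Steps most likely to fail**

1. Step 8. The zinc cyclopropoxide may be O-acylated by the active ester before it has opened. The homoenolate may be protonated or undergo β-hydride elimination to the vinyl ketone. The alkyl radical may dimerize or be reduced. The β-alkoxy ketone product may lose the C4 oxygen by base-induced elimination. The fallback replaces the strain-release coupling by a radical conjugate addition that forms the same C2′–C3′ bond with reversed polarity at C2′; it sets out from 9 and 5 and comes back to the route at 12. Ester 9 is converted with MeNH(OMe)·HCl and i-PrMgCl (THF, −20 °C) into the Weinreb amide N-methoxy-N-methyl-2-[(4S)-2,2,4-trimethyl-1,3-dioxolan-4-yl]acetamide F1. Vinylmagnesium bromide (THF, 0 °C, cold acidic quench) then gives the vinyl ketone 1-[(4S)-2,2,4-trimethyl-1,3-dioxolan-4-yl]but-3-en-2-one F2. The primary radical released from 5 under photoredox conditions (Ru(bpy)3(PF6)2, Hantzsch ester, i-Pr2NEt, blue LED, CH2Cl2) should add to the terminal CH2 of F2 in a decarboxylative Giese reaction and give 12 after hydrogen-atom transfer to the α-keto radical.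

2. Step 13. Hydrogen-atom transfer may also reach the butenolide alkene. The cobalt peroxide may be over-reduced to the tertiary alcohol, which would close to a tetrahydrofuran by oxa-Michael addition. The capture of O2 by the planar C6 radical has no facial bias, so part of the material necessarily ends as the C6 epimer. The fallback replaces the radical peroxidation by an ionic one and answers the first two processes; it sets out from 17 and comes back to the route at 19. Acid-catalysed Markovnikov addition of hydrogen peroxide through the tertiary C6 cation (50% H2O2, cat. H2SO4, Et2O, 0 °C), a classical perhydrolysis of 2-methyl-1-alkenes, should give the free hydroperoxide (5S)-5-{11-{4-[(tert-butyldimethylsilyl)oxy]phenyl}-2-hydroperoxy-2-methylundecyl}-5-methylfuran-2(5H)-one F3 as both C6 epimers, the unprotonated butenolide being inert. TBAF/AcOH then removes the aryl silyl ether to give 19, which is closed as in step 14. No known method is expected to control the C6 face in either variant, so the (6R) epimer is isolated after ring closure in both.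

3. Step 12. The α-hydroxy aldehyde 15 may dimerize or self-condense before it is olefinated. Erosion of Z selectivity would leave (E)-enoate that cannot lactonize. The free tertiary alkoxide may interfere under the strongly basic conditions. The fallback replaces the intermolecular olefination by an intramolecular one whose ring geometry enforces the cis alkene; it sets out from 15 and comes back to the route at 17. Heating 15 with (triphenylphosphoranylidene)ketene (Bestmann's ylide, toluene, 80 °C) should acylate the tertiary hydroxyl to give the ester ylide (2S)-13-{4-[(tert-butyldimethylsilyl)oxy]phenyl}-2-methyl-4-methylidene-1-oxotridecan-2-yl (triphenylphosphoranylidene)acetate F4. F4 should close by intramolecular Wittig reaction onto the aldehyde and give 17 directly.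

**Further compounds**

F1 | step 8 | N-methoxy-N-methyl-2-[(4S)-2,2,4-trimethyl-1,3-dioxolan-4-yl]acetamide | C[C@]1(CC(=O)N(C)OC)COC(C)(C)O1
F2 | step 8 | 1-[(4S)-2,2,4-trimethyl-1,3-dioxolan-4-yl]but-3-en-2-one | C[C@]1(CC(=O)C=C)COC(C)(C)O1
F3 | step 13 | (5S)-5-{11-{4-[(tert-butyldimethylsilyl)oxy]phenyl}-2-hydroperoxy-2-methylundecyl}-5-methylfuran-2(5H)-one, both epimers at the peroxide carbon | C[C@]1(CC(C)(OO)CCCCCCCCCc2ccc(O[Si](C)(C)C(C)(C)C)cc2)C=CC(=O)O1
F4 | step 12 | (2S)-13-{4-[(tert-butyldimethylsilyl)oxy]phenyl}-2-methyl-4-methylidene-1-oxotridecan-2-yl (triphenylphosphoranylidene)acetate | C[C@](OC(=O)C=P(c1ccccc1)(c1ccccc1)c1ccccc1)(CC(=C)CCCCCCCCCc1ccc(O[Si](C)(C)C(C)(C)C)cc1)C=O
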